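**Plan** (ring atoms carry the target's 7-oxabicyclo[4.1.0]heptane numbers throughout: C1 = oxirane carbon with CH2OBz, C2/C3 = acetoxy carbons, C4/C5 = carbinol carbons, C6 = oxirane CH)
1. Retrosynthesis removes the esters and both oxirane oxygens to reach a cyclohexa-1,4-diene (C1=C6, C3=C4) whose C2 and C5 oxygens are cis, then cuts C1–C6 and C3–C4.
2. Enabling feature: these two bonds face each other across the six-membered ring, and each half between them is one oxygen-bearing sp3 carbon (C2 or C5) flanked by two carbons that can be sp2. The carbocycle is therefore the sum of two penta-1,4-dien-3-ol units, and the 1,4-related C2/C5 oxygens can be clamped by one silicon atom.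
3. Forward: the mixed silaketal of the two dienols undergoes a tandem double ring-closing metathesis. The seven-membered dioxasilepine forms first (C3=C4), then the carbocycle across it (C1=C6), giving a 2,4-dioxa-3-silabicyclo[3.2.2]nonadiene.
4. After the clamp is removed, the oxirane is made by Sharpless epoxidation of C1=C6; C5 is inverted by Mitsunobu reaction; C3=C4 is epoxidised under hydroxyl direction and opened at C3 by acetate.
5. Stereochemistry: C2 comes from a Sharpless kinetic resolution; C5 is set cis to C2 by the tether and then inverted; C1/C6 from L-(+)-tartrate matched with the ring hydroxyls; C3/C4 from directed epoxidation and SN2 opening.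

Key step: step 6

**Step 1**
Reactants: 1 acrolein; 2 methyl acrylate
Product: 3 methyl 3-hydroxy-2-methylidenepent-4-enoate (racemic)
Conditions: DABCO (0.15 equiv), methyl acrylate (3 equiv), MeOH, 0 °C to 20 °C
Reagents that add atoms: none
Why: Morita–Baylis–Hillman reaction; the DABCO–acrylate zwitterion adds 1,2 to the aldehyde of acrolein, and excess acrylate suppresses self-coupling of acrolein.

**Step 2**
Reactants: 3 methyl 3-hydroxy-2-methylidenepent-4-enoate (racemic)
Product: 4 methyl (3R)-3-hydroxy-2-methylidenepent-4-enoate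
Conditions: Ti(OiPr)4 (0.1 equiv), D-(−)-diisopropyl tartrate (0.15 equiv), t-BuOOH (0.6 equiv), 4 Å MS, CH2Cl2, −20 °C
Reagents that add atoms: none
Why: Sharpless kinetic resolution; only the vinyl group is epoxidised (the acrylate alkene is too electron-poor), D-(−)-tartrate consumes the (S)-enantiomer as its erythro epoxy alcohol and leaves (R)-4, which becomes C2 of the target.

**Step 3**
Reactants: 4 methyl (3R)-3-hydroxy-2-methylidenepent-4-enoate
Product: 5 (3R)-2-methylidenepent-4-ene-1,3-diol
Conditions: iBu2AlH (3.5 equiv), CH2Cl2, −78 °C to 0 °C; aqueous KNaC4H4O6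
Reagents that add atoms: none
Why: 1,2-reduction of the α-methylene ester to the primary allylic alcohol; the stereocentre is not involved.

**Step 4**
Reactants: 5 (3R)-2-methylidenepent-4-ene-1,3-diol
Product: 6 (3R)-2-{[tert-butyl(dimethyl)silyl]oxymethyl}penta-1,4-dien-3-ol
Conditions: TBSCl (1.05 equiv), imidazole, CH2Cl2, −20 °C
Reagents that add atoms: tert-butyl(chloro)dimethylsilane, CC(C)(C)[Si](C)(C)Cl
Why: chemoselective silylation of the primary over the hindered secondary bis-allylic hydroxyl; the primary oxygen stays masked through the metathesis and is released later together with the tether.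

**Step 5**
Reactants: 7 penta-1,4-dien-3-ol; 6 (3R)-2-{[tert-butyl(dimethyl)silyl]oxymethyl}penta-1,4-dien-3-ol
Product: 9 {[(3R)-2-{[tert-butyl(dimethyl)silyl]oxymethyl}penta-1,4-dien-3-yl]oxy}(penta-1,4-dien-3-yloxy)di(propan-2-yl)silane, via chlorosilyl ether 8 (not isolated)
Conditions: 7, iPr2SiCl2 (3 equiv), imidazole, CH2Cl2, 0 °C; excess silane removed in vacuo; then 6, imidazole, DMF, 20 °C
Reagents that add atoms: dichlorodi(propan-2-yl)silane, CC(C)[Si](Cl)(Cl)C(C)C
Why: stepwise formation of an unsymmetrical dialkoxysilane (temporary silicon tether); the cheap dienol is first converted to the monochlorosilane with excess dichlorosilane, which then silylates 6.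

**Step 6**
Reactants: 9 mixed silaketal
Product: 11 tert-butyl{[(1S,5R)-3,3-di(propan-2-yl)-2,4-dioxa-3-silabicyclo[3.2.2]nona-6,8-dien-6-yl]methoxy}dimethylsilane (the cis-3,6-dioxy-cyclohexa-1,4-diene clamped by O–Si–O), via dioxasilepine 10 (not isolated)
Conditions: second-generation Hoveyda–Grubbs catalyst RuCl2(H2IMes)(=CH-C6H4-2-OiPr) (10 mol %), 1,4-benzoquinone (20 mol %), toluene (2 mM), 80 °C, argon sparge
Reagents that add atoms: none
Why: Both closures are Chauvin olefin metatheses through ruthenacyclobutanes, and each releases ethene. The first joins the two unhindered vinyl groups (future C3=C4) into the seven-membered 4,7-dihydro-1,3,2-dioxasilepine 10; the closest known reaction type is temporary silicon-tethered ring-closing metathesis of silaketals of prochiral penta-1,4-dien-3-ol. The second joins the remaining vinyl group on C5 and the 1,1-disubstituted alkene on C2 across that ring (bridging closure of the six-membered carbocycle, as in ring-closing metathesis to bridged bicycloalkenes), which makes the trisubstituted C1=C6 bond. Only the silepine with its two alkenyl groups cis can bridge, so the three-atom O–Si–O clamp relays the configuration of C2 to C5; the trans isomer can reopen with ethene and close again because its disubstituted ring alkene stays metathesis-active. The step needs ring closure over oligomerisation and no migration of the skipped diene towards an arene; high dilution, ethene removal and benzoquinone serve this, and neither dienol can close on itself (a cyclopropene would result), so only the cross-union is productive.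

**Step 7**
Reactants: 11 bicyclic silylene
Product: 12 (1R,4S)-2-(hydroxymethyl)cyclohexa-2,5-diene-1,4-diol (cis-1,4-diol)
Conditions: Bu4NF (4 equiv), AcOH (4 equiv), THF, 0 °C to 20 °C
Reagents that add atoms: none
Why: fluoride cleaves the silylene and the TBS ether in one pot; acetic acid buffering avoids acid- or base-induced dehydration of the cyclohexa-2,5-diene-1,4-diol to an arene.

**Step 8**
Reactants: 12 triol
Product: 13 (1R,2R,5S,6S)-1-(hydroxymethyl)-7-oxabicyclo[4.1.0]hept-3-ene-2,5-diol (oxirane and both ring hydroxyls on one face)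
Conditions: Ti(OiPr)4 (1.1 equiv), L-(+)-diisopropyl tartrate (1.3 equiv), t-BuOOH (2 equiv), 4 Å MS, CH2Cl2, −25 °C
Reagents that add atoms: tert-butyl hydroperoxide, CC(C)(C)OO
Why: Katsuki–Sharpless asymmetric epoxidation through the primary allylic alcohol; L-(+)-tartrate delivers oxygen to the face of C1=C6 that also carries C2-OH and C5-OH (matched case), while C3=C4, flanked only by cyclic secondary allylic alcohols, is a poor substrate and survives.

**Step 9**
Reactants: 13 epoxy triol
Product: 14 [(1R,2R,5S,6S)-2,5-dihydroxy-7-oxabicyclo[4.1.0]hept-3-en-1-yl]methyl benzoate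
Conditions: BzCl (1.05 equiv), 2,4,6-collidine, CH2Cl2, −78 °C to −30 °C
Reagents that add atoms: benzoyl chloride, O=C(Cl)c1ccccc1
Why: selective acylation of the primary hydroxyl at low temperature; the two secondary hydroxyls next to the oxirane carbons react more slowly.

**Step 10**
Reactants: 14 diol benzoate
Product: 15 [(1R,2R,5R,6S)-5-(chloroacetoxy)-2-hydroxy-7-oxabicyclo[4.1.0]hept-3-en-1-yl]methyl benzoate
Conditions: ClCH2CO2H (1.5 equiv), PPh3 (1.5 equiv), DIAD (1.5 equiv), toluene/THF, 0 °C
Reagents that add atoms: chloroacetic acid, OC(=O)CCl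
Why: Mitsunobu reaction; SN2 displacement of the oxyphosphonium ion at allylic C5 by chloroacetate inverts C5 (now trans to the oxirane), whereas C2-OH sits next to the quaternary C1 (neopentyl-like) and cannot be displaced.

**Step 11**
Reactants: 15 chloroacetate
Product: 16 bis-epoxide (15 with a second oxirane at C3–C4 on the same face as the C1–C6 oxirane and C2-OH; C5 ester on the opposite face)
Conditions: mCPBA (1.5 equiv), Na2HPO4, CH2Cl2, 0 °C to 20 °C
Reagents that add atoms: 3-chloroperoxybenzoic acid, O=C(OO)c1cccc(Cl)c1
Why: Henbest hydroxyl-directed epoxidation; hydrogen bonding to C2-OH delivers oxygen to its own face of C3=C4, and the C5 ester shields the other face; this fixes the C4 oxygen.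

**Step 12**
Reactants: 16 bis-epoxide alcohol
Product: 17 2-O-acetate of 16
Conditions: Ac2O, pyridine, DMAP (cat.), CH2Cl2, 0 °C to 20 °C
Reagents that add atoms: acetic anhydride, CC(=O)OC(C)=O
Why: standard acetylation of the only free hydroxyl; it installs the C2 acetate before C4-OH is unveiled.

**Step 13**
Reactants: 17 bis-epoxide acetate
Product: 18 5-O-chloroacetyl derivative of the target (C3-OAc trans to C2-OAc, C4-OH free)
Conditions: AcOH (3 equiv), Co(salen)(OAc) (trivalent cobalt; salen = N,N′-ethylenebis(salicylideneiminate); 5 mol %), tert-butyl methyl ether, 20 °C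
Reagents that add atoms: acetic acid, CC(=O)O
Why: Lewis-acid-assisted SN2 opening of the disubstituted oxirane by carboxylate; acetate attacks C3 anti to the oxirane oxygen because its neighbour C2-OAc lies on the far face, whereas approach to C4 (and to C6 of the other oxirane) is blocked by the syn C5 ester and C1 is quaternary; C3 is inverted, C4 keeps its oxygen, and the chloroacetyl group is a poor neighbouring participant.

**Step 14**
Reactants: 18 chloroacetate
Product: 19 [(1S,2R,3S,4R,5R,6S)-2,3-bis(acetyloxy)-4,5-dihydroxy-7-oxabicyclo[4.1.0]heptan-1-yl]methyl benzoate (target)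
Conditions: iPr2NEtH+ −S2C–NHNH2 (hydrazinedithiocarbonate, 3 equiv), 2,6-lutidine/AcOH buffer, 1,4-dioxane/H2O, 20 °C
Reagents that add atoms: none
Why: selective dechloroacetylation; S-alkylation of the dithiocarbazate at CH2Cl followed by intramolecular aminolysis releases C5-OH under near-neutral conditions that leave the acetates, the benzoate and the oxirane alone and do not promote acetyl migration.

**Compound list**
1 | acrolein | C=CC=O | starting material
2 | methyl acrylate | C=CC(=O)OC | starting material
3 | methyl 3-hydroxy-2-methylidenepent-4-enoate (racemic) | C=CC(O)C(=C)C(=O)OC | intermediate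
4 | methyl (3R)-3-hydroxy-2-methylidenepent-4-enoate | C=C[C@@H](O)C(=C)C(=O)OC | intermediate
5 | (3R)-2-methylidenepent-4-ene-1,3-diol | C=C[C@@H](O)C(=C)CO | intermediate
6 | (3R)-2-{[tert-butyl(dimethyl)silyl]oxymethyl}penta-1,4-dien-3-ol | C=C[C@@H](O)C(=C)CO[Si](C)(C)C(C)(C)C | intermediate
7 | penta-1,4-dien-3-ol | C=CC(O)C=C | starting material
8 | chloro(penta-1,4-dien-3-yloxy)di(propan-2-yl)silane | C=CC(O[Si](Cl)(C(C)C)C(C)C)C=C | intermediate
9 | {[(3R)-2-{[tert-butyl(dimethyl)silyl]oxymethyl}penta-1,4-dien-3-yl]oxy}(penta-1,4-dien-3-yloxy)di(propan-2-yl)silane | C=C[C@@H](O[Si](C(C)C)(C(C)C)OC(C=C)C=C)C(=C)CO[Si](C)(C)C(C)(C)C | intermediate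
10 | (4R,7R)-4-ethenyl-7-(3-{[tert-butyl(dimethyl)silyl]oxy}prop-1-en-2-yl)-2,2-di(propan-2-yl)-4,7-dihydro-1,3,2-dioxasilepine (cis) | C=C[C@@H]1C=C[C@H](C(=C)CO[Si](C)(C)C(C)(C)C)O[Si](C(C)C)(C(C)C)O1 | intermediate
11 | tert-butyl{[(1S,5R)-3,3-di(propan-2-yl)-2,4-dioxa-3-silabicyclo[3.2.2]nona-6,8-dien-6-yl]methoxy}dimethylsilane | C1=C[C@H]2C=C(CO[Si](C)(C)C(C)(C)C)[C@@H]1O[Si](C(C)C)(C(C)C)O2 | intermediate
12 | (1R,4S)-2-(hydroxymethyl)cyclohexa-2,5-diene-1,4-diol | C1=C[C@H](O)C=C(CO)[C@@H]1O | intermediate
13 | (1R,2R,5S,6S)-1-(hydroxymethyl)-7-oxabicyclo[4.1.0]hept-3-ene-2,5-diol | C1=C[C@H](O)[C@@H]2O[C@]2(CO)[C@@H]1O | intermediate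
14 | [(1R,2R,5S,6S)-2,5-dihydroxy-7-oxabicyclo[4.1.0]hept-3-en-1-yl]methyl benzoate | C1=C[C@H](O)[C@@H]2O[C@]2(COC(=O)c2ccccc2)[C@@H]1O | intermediate
15 | [(1R,2R,5R,6S)-5-(chloroacetoxy)-2-hydroxy-7-oxabicyclo[4.1.0]hept-3-en-1-yl]methyl benzoate | C1=C[C@@H](OC(=O)CCl)[C@@H]2O[C@]2(COC(=O)c2ccccc2)[C@@H]1O | intermediate
16 | bis-epoxide: 15 with a C3–C4 oxirane on the face of the C1–C6 oxirane and C2-OH | O1[C@@H]2[C@H]1[C@@H](OC(=O)CCl)[C@@H]1O[C@]1(COC(=O)c1ccccc1)[C@@H]2O | intermediate
17 | 2-O-acetate of 16 | O1[C@@H]2[C@H]1[C@@H](OC(=O)CCl)[C@@H]1O[C@]1(COC(=O)c1ccccc1)[C@@H]2OC(C)=O | intermediate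
18 | 5-O-chloroacetyl derivative of the target | CC(=O)O[C@H]1[C@H](O)[C@@H](OC(=O)CCl)[C@@H]2O[C@]2(COC(=O)c2ccccc2)[C@@H]1OC(C)=O | intermediate
19 | [(1S,2R,3S,4R,5R,6S)-2,3-bis(acetyloxy)-4,5-dihydroxy-7-oxabicyclo[4.1.0]heptan-1-yl]methyl benzoate | CC(=O)O[C@H]1[C@H](O)[C@@H](O)[C@@H]2O[C@]2(COC(=O)c2ccccc2)[C@@H]1OC(C)=O | target

**Total step count:** 14. **Longest linear sequence:** 14 steps (1/2 to 19; dienol 7 enters at step 5).

**Steps most likely to fail**

Step 6. The second, bridging ring closure may not occur (the reaction stops at the monocycle or oligomerises), or the skipped diene may isomerise and aromatise. Fallback: starting from 9, the first metathesis alone is run at 40 °C with the second-generation Grubbs catalyst RuCl2(H2IMes)(PCy3)(=CHPh), and the cis-dioxasilepine 10 is isolated. Both silicon groups are removed with Bu4NF/AcOH to give (3R,4Z,6R)-2-methylideneocta-4,7-diene-1,3,6-triol F1. This open (Z)-1,4,7-triene is then closed to the cyclohexa-1,4-diene by an ordinary untethered ring-closing metathesis, which needs no bridged transition state and returns to the route at 12.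

Step 10. The redox condensation may activate the wrong hydroxyl, or the activated allylic system may react by SN2′ attack or elimination instead of direct inversion. Fallback: starting from 14, the less hindered C5 hydroxyl is sulfonylated selectively with Tf2O/pyridine at −40 °C to give [(1R,2R,5S,6S)-2-hydroxy-5-(trifluoromethanesulfonyloxy)-7-oxabicyclo[4.1.0]hept-3-en-1-yl]methyl benzoate F2. The isolated triflate is displaced with CsO2CCH2Cl/18-crown-6 in toluene (sulfonate displacement with inversion), which returns to the route at 15.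

Step 13. Acetate may enter at C4 instead of C3, the C5 ester may participate and deliver a cis product, or the trisubstituted oxirane may open in competition. Fallback: starting from 17, the chloroacetyl group is removed first with hydrazinedithiocarbonate to give the C5 alcohol of 17 F3. This is silylated (TBSOTf, 2,6-lutidine, −78 °C) to the C5 tert-butyldimethylsilyl ether of 17 F4, whose bulky, non-participating group blocks the C4 side. Acetolysis as in step 13 then gives the 5-O-tert-butyldimethylsilyl ether of the target F5, and HF·pyridine in THF/pyridine at 0 °C returns to the route at 19.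

**Further compounds**
F1 | step 6 | (3R,4Z,6R)-2-methylideneocta-4,7-diene-1,3,6-triol | C=C[C@@H](O)/C=C\[C@H](C(=C)CO)O
F2 | step 10 | [(1R,2R,5S,6S)-2-hydroxy-5-(trifluoromethanesulfonyloxy)-7-oxabicyclo[4.1.0]hept-3-en-1-yl]methyl benzoate | C1=C[C@H](OS(=O)(=O)C(F)(F)F)[C@@H]2O[C@]2(COC(=O)c2ccccc2)[C@@H]1O
F3 | step 13 | C5 alcohol of 17 (chloroacetyl removed) | O1[C@@H]2[C@H]1[C@@H](O)[C@@H]1O[C@]1(COC(=O)c1ccccc1)[C@@H]2OC(C)=O
F4 | step 13 | C5 tert-butyldimethylsilyl ether of 17 | O1[C@@H]2[C@H]1[C@@H](O[Si](C)(C)C(C)(C)C)[C@@H]1O[C@]1(COC(=O)c1ccccc1)[C@@H]2OC(C)=O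
F5 | step 13 | 5-O-tert-butyldimethylsilyl ether of the target | CC(=O)O[C@H]1[C@H](O)[C@@H](O[Si](C)(C)C(C)(C)C)[C@@H]2O[C@]2(COC(=O)c2ccccc2)[C@@H]1OC(C)=O
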